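**Plan**

Numbering: C1 = tertiary carbinol bearing C7H2OBz, C2 and C3 = CH(OAc), C4=C5 = ring alkene, C6 = CH(OBz).
Enabling feature: on the cyclohexene ring the C6 benzoate is allylic to C4=C5 and cis-vicinal to the free tertiary C1–OH. This is the pattern left when an O1 benzoyl group traps a C4–C5–C6 allyl cation through a cis-fused 1,3-dioxolan-2-ylium ring and is then hydrolysed.
Cuts, in order: the two acetyl C–O bonds; C5–H back to C5–Br; C6–O6 together with re-closure of C4–C6 (cyclohexene → CBr2-bridged cyclopentane); C4–C5/C5–C6 (carbene); the benzoyl C–O bonds; C1–O1/C7–O7 (dihydroxylation); C1=C7 (methylenation); C4=C6 (metathesis); C1–C6 (vinyl addition).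
Forward: a C1–C4 chain from D-arabinose is extended by vinyl and the five-membered ring C1–C2–C3–C4–C6 closes by metathesis. C7 and then C5 are added one carbon at a time, and the six-membered ring appears only in the ring expansion.
Stereochemistry: C2 and C3 are C2 and C3 of D-arabinose. C1 comes from osmylation anti to O2. C6 is relayed from C1 by the cis ring fusion of the acyloxonium ion.

Key step: step 12

Remark (convention and one assumption): with C1→C6 drawn clockwise, O2 and C7 point up and O1, O3 and O6 point down. Dibromocarbene is assumed to add mainly to the upper face, and a lower-face adduct would feed the same cation.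

**Route**

Step 1
Reactants: 1 D-arabinose
Product: 2 methyl D-arabinofuranoside (anomeric mixture)
Conditions: MeOH, HCl (cat.), rt, short contact; neutralised with basic resin
Reagents that add atoms: methanol, CO
Why: Fischer glycosidation under kinetic control stops at the furanosides, which ties O4 into the ring and leaves O5 as the only primary hydroxyl, the anomeric mixture being irrelevant because C1 is unmasked again in step 4.

Step 2
Reactants: 2 methyl D-arabinofuranoside
Product: 3 methyl 5-deoxy-5-iodo-D-arabinofuranoside (anomeric mixture)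
Conditions: I2, PPh3, imidazole, THF, rt → 50 °C
Reagents that add atoms: iodine, II
Why: Garegg–Samuelsson (Appel-type) iodination proceeds by SN2 displacement of an alkoxyphosphonium ion and therefore takes the primary C5–OH ahead of the two secondary ring hydroxyls without touching a stereocentre.

Step 3
Reactants: 3 methyl 5-deoxy-5-iodo-D-arabinofuranoside
Product: 4 methyl 2,3-bis-O-(tert-butyldimethylsilyl)-5-deoxy-5-iodo-D-arabinofuranoside (anomeric mixture)
Conditions: TBSOTf, 2,6-lutidine, CH2Cl2, 0 °C → rt
Reagents that add atoms: tert-butyldimethylsilyl triflate, CC(C)(C)[Si](C)(C)OS(=O)(=O)C(F)(F)F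
Why: Silyl triflate with a hindered pyridine base silylates both hydroxyls of the trans-diol, and TBS is chosen because it cannot act as a neighbouring group in step 12 and tolerates zinc, Grignard reagent, ylide, two-phase hydroxide and silver(I).

Step 4
Reactants: 4 methyl 2,3-bis-O-TBS-5-deoxy-5-iodo-D-arabinofuranoside
Product: 5 (2S,3R)-2,3-bis(tert-butyldimethylsilyloxy)pent-4-enal
Conditions: Zn dust (activated), THF–H2O (4:1), ultrasound, 40 °C; used crude
Reagents that add atoms: none
Why: In the Bernet–Vasella reductive fragmentation zinc inserts into C5–I, the ring C4–O bond is expelled to form the vinyl group, and the released hemiacetal alkoxide loses methoxide to give the aldehyde, so sugar C2 and C3 pass unchanged into C2 and C3 of the target.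

Step 5
Reactants: 5 (2S,3R)-2,3-bis(TBSO)pent-4-enal; 6 vinylmagnesium bromide
Product: 7 (4R,5R)-4,5-bis(tert-butyldimethylsilyloxy)hepta-1,6-dien-3-ol (C3 epimers)
Conditions: THF, −78 → −20 °C; aq. NH4Cl
Reagents that add atoms: vinylmagnesium bromide 6, C=C[Mg]Br
Why: Grignard 1,2-addition to the α-silyloxy aldehyde is fast at low temperature so C2 should not epimerise, and the new carbinol centre needs no control because step 7 removes it.

Step 6
Reactants: 7 (4R,5R)-4,5-bis(TBSO)hepta-1,6-dien-3-ol
Product: 8 (4R,5R)-4,5-bis(tert-butyldimethylsilyloxy)cyclopent-2-en-1-ol (C1 epimers, silyloxy groups trans)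
Conditions: Grubbs II (3 mol %), CH2Cl2, 40 °C
Reagents that add atoms: none
Why: Ring-closing metathesis of a 1,6-diene with two monosubstituted alkenes to a cyclopentene is driven by loss of ethene and tolerates a free allylic hydroxyl and silyl ethers.

Step 7
Reactants: 8 (4R,5R)-4,5-bis(TBSO)cyclopent-2-en-1-ol
Product: 9 (4R,5S)-4,5-bis(tert-butyldimethylsilyloxy)cyclopent-2-en-1-one (trans)
Conditions: Dess–Martin periodinane, CH2Cl2, 0 °C → rt
Reagents that add atoms: none
Why: Dess–Martin oxidation of the secondary allylic alcohol is mild and near neutral, merges both carbinol epimers into one enone, and leaves the α-silyloxy centre C2 in its more stable trans relation to O3.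

Step 8
Reactants: 9 (4R,5S)-4,5-bis(TBSO)cyclopent-2-en-1-one
Product: 10 (3R,4R)-3,4-bis(tert-butyldimethylsilyloxy)-5-methylidenecyclopent-1-ene
Conditions: Ph3PCH3Br, KOtBu, THF, 0 °C; then 9, −78 → 0 °C
Reagents that add atoms: methyltriphenylphosphonium bromide, C[P+](c1ccccc1)(c1ccccc1)c1ccccc1.[Br-]
Why: Wittig methylenation with the non-stabilised ylide adds 1,2 to the enone carbonyl and delivers C7, any enolisation at C2 returns to the favoured trans isomer, and the resulting transoid diene cannot serve as a Diels–Alder diene.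

Step 9
Reactants: 10 (3R,4R)-3,4-bis(TBSO)-5-methylidenecyclopent-1-ene; 11 water
Product: 12 (1R,4R,5S)-4,5-bis(tert-butyldimethylsilyloxy)-1-(hydroxymethyl)cyclopent-2-en-1-ol (O1 down, C7 up)
Conditions: OsO4 (2 mol %), NMO (1.0 equiv), acetone–H2O, 0 °C
Reagents that add atoms: osmium tetroxide, O=[Os](=O)(=O)=O; N-methylmorpholine N-oxide, C[N+]1([O-])CCOCC1; water 11, O
Why: Upjohn dihydroxylation with one equivalent of oxidant should take the open 1,1-disubstituted exocyclic alkene ahead of the ring cis-alkene next to the C3 silyl ether, and osmium approaches anti to the adjacent allylic C2–OTBS (Kishi-type 1,2-induction), which sets C1 with O1 trans to O2 and C7 cis to O2.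

Step 10
Reactants: 12 (1R,4R,5S)-4,5-bis(TBSO)-1-(hydroxymethyl)cyclopent-2-en-1-ol; 13 benzoyl chloride
Product: 14 (1R,4R,5S)-1-benzoyloxy-1-(benzoyloxymethyl)-4,5-bis(tert-butyldimethylsilyloxy)cyclopent-2-ene
Conditions: BzCl (excess), DMAP (cat.), pyridine, 0 → 65 °C
Reagents that add atoms: benzoyl chloride 13, O=C(Cl)c1ccccc1
Why: DMAP-catalysed acylation esterifies the primary O7 first and the tertiary allylic O1 on warming, under basic conditions that cannot ionise the C1–O bond, so both benzoyl groups of the target enter in one operation.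

Step 11
Reactants: 14 (1R,4R,5S)-1-benzoyloxy-1-(benzoyloxymethyl)-4,5-bis(TBSO)cyclopent-2-ene; 15 bromoform
Product: 16 (1R,2R,3S,4R,5S)-2-benzoyloxy-2-(benzoyloxymethyl)-6,6-dibromo-3,4-bis(tert-butyldimethylsilyloxy)bicyclo[3.1.0]hexane (CBr2 bridge = C5, on the upper face with C7)
Conditions: CHBr3, 50% aq. NaOH, BnEt3NCl (cat.), CH2Cl2, 0 °C → rt, vigorous stirring
Reagents that add atoms: bromoform 15, BrC(Br)Br
Why: Makosza two-phase generation of dibromocarbene followed by its concerted, stereospecific [2+1] cycloaddition to the only alkene gives the cis-fused cyclopropane, expected anti to O1 and O3, while hydroxide stays in the aqueous layer so the lipophilic, hindered benzoates and silyl ethers should persist.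

Step 12
Reactants: 16 (1R,2R,3S,4R,5S)-2-benzoyloxy-2-(benzoyloxymethyl)-6,6-dibromo-3,4-bis(TBSO)bicyclo[3.1.0]hexane; 11 water
Product: 20 (1S,2S,3R,6R)-6-benzoyloxy-1-(benzoyloxymethyl)-5-bromo-2,3-bis(tert-butyldimethylsilyloxy)cyclohex-4-en-1-ol, via bromocyclohexenyl cation 17 (not isolated), via dioxolanylium triflate 18 (not isolated), via orthoacid 19 (not isolated)
Conditions: AgOTf, 2,6-di-tert-butyl-4-methylpyridine, ClCH2CH2Cl, dark, rt → 60 °C; then THF–H2O, NaHCO3, rt
Reagents that add atoms: water 11, O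
Why: Silver(I) pulls off the endo bromide while the shared C4–C6 bond opens in the disrotatory 2π-electrocyclic sense required by the Woodward–Hoffmann–DePuy rule, so the six-membered ring arises by ring expansion of the bicyclo[3.1.0]hexane to the planar 2-bromocyclohexenyl cation 17 and not by a cyclisation, and a cyclopropane on either face would give the same ion. The closest known reaction type is the silver-promoted opening of ring-fused gem-dibromocyclopropanes with capture of the allyl cation by carboxylate, water or a tethered heteroatom, combined here with the acyloxonium participation familiar from Woodward–Prévost and Koenigs–Knorr chemistry. The carbonyl oxygen of the O1 benzoate closes the temporary 1,3-dioxolan-2-ylium ring of 18 on C6 in a 5-exo-trig mode, and since a five-membered ring spanning C1–C6 can only be cis-fused, the C1 stereocentre alone fixes the new C6 centre with O6 cis to O1. The step needs attack at C6 rather than C4 and on the O1 face: O2 and O3 carry silyl ethers that cannot participate, no external nucleophile is present until 18 has formed, and the O7 benzoate could reach C6 only from the opposite face through a six-membered ring, the entropically slower closure. Water 11 then adds to the acyloxonium carbon to give orthoacid 19, whose reversible opening under bicarbonate lets the benzoyl group settle on the secondary O6 and leaves the crowded tertiary O1 as the free hydroxyl, the thermodynamic resting point. The hindered pyridine base keeps the medium free of triflic acid, so the TBS ethers, the O7 benzoate and the allylic C3–O bond should survive.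

Step 13
Reactants: 20 (1S,2S,3R,6R)-6-benzoyloxy-1-(benzoyloxymethyl)-5-bromo-2,3-bis(TBSO)cyclohex-4-en-1-ol
Product: 21 (1S,2S,3R,6S)-6-benzoyloxy-1-(benzoyloxymethyl)-2,3-bis(tert-butyldimethylsilyloxy)cyclohex-4-en-1-ol
Conditions: Bu3SnH, AIBN (cat.), toluene, 85 °C
Reagents that add atoms: none
Why: In this radical-chain hydrodehalogenation the stannyl radical abstracts the vinylic bromine and the σ-vinyl radical takes hydrogen from the tin hydride, a method preferred to palladium(0)/hydride because it cannot ionise the allylic C6 benzoate, cannot fragment to a cyclic allene, and touches no stereocentre.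

Step 14
Reactants: 21 (1S,2S,3R,6S)-6-benzoyloxy-1-(benzoyloxymethyl)-2,3-bis(TBSO)cyclohex-4-en-1-ol
Product: 22 (1R,2S,3R,6S)-6-benzoyloxy-1-(benzoyloxymethyl)cyclohex-4-ene-1,2,3-triol
Conditions: HF·pyridine, pyridine–THF, 0 °C → rt
Reagents that add atoms: none
Why: Fluoride-driven Si–O cleavage in the weakly acidic, pyridine-buffered medium removes both secondary TBS ethers without forming the alkoxides that would set off benzoyl migration.

Step 15
Reactants: 22 (1R,2S,3R,6S)-6-benzoyloxy-1-(benzoyloxymethyl)cyclohex-4-ene-1,2,3-triol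
Product: 23 (1S,2S,3R,6S)-2,3-diacetoxy-6-benzoyloxy-1-(benzoyloxymethyl)cyclohex-4-en-1-ol
Conditions: Ac2O, pyridine, 0 °C → rt
Reagents that add atoms: acetic anhydride, CC(=O)OC(C)=O
Why: Pyridine-mediated acetylation esterifies the two secondary hydroxyls at C2 and C3, whereas the tertiary C1–OH, surrounded by three substituted carbons, should stay free under these unforced conditions.

**Compound list**

1 | D-arabinose | O=C[C@@H](O)[C@H](O)[C@H](O)CO | starting material
2 | methyl D-arabinofuranoside (anomeric mixture) | COC1O[C@H](CO)[C@@H](O)[C@@H]1O | intermediate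
3 | methyl 5-deoxy-5-iodo-D-arabinofuranoside (anomeric mixture) | COC1O[C@H](CI)[C@@H](O)[C@@H]1O | intermediate
4 | methyl 2,3-bis-O-TBS-5-deoxy-5-iodo-D-arabinofuranoside (anomeric mixture) | COC1O[C@H](CI)[C@@H](O[Si](C)(C)C(C)(C)C)[C@@H]1O[Si](C)(C)C(C)(C)C | intermediate
5 | (2S,3R)-2,3-bis(TBSO)pent-4-enal | O=C[C@@H](O[Si](C)(C)C(C)(C)C)[C@H](O[Si](C)(C)C(C)(C)C)C=C | intermediate
6 | vinylmagnesium bromide | C=C[Mg]Br | starting material
7 | (4R,5R)-4,5-bis(TBSO)hepta-1,6-dien-3-ol (C3 epimers) | C=CC(O)[C@@H](O[Si](C)(C)C(C)(C)C)[C@H](O[Si](C)(C)C(C)(C)C)C=C | intermediate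
8 | (4R,5R)-4,5-bis(TBSO)cyclopent-2-en-1-ol (C1 epimers) | CC(C)(C)[Si](C)(C)O[C@@H]1C=CC(O)[C@H]1O[Si](C)(C)C(C)(C)C | intermediate
9 | (4R,5S)-4,5-bis(TBSO)cyclopent-2-en-1-one | CC(C)(C)[Si](C)(C)O[C@@H]1C=CC(=O)[C@H]1O[Si](C)(C)C(C)(C)C | intermediate
10 | (3R,4R)-3,4-bis(TBSO)-5-methylidenecyclopent-1-ene | CC(C)(C)[Si](C)(C)O[C@@H]1C=CC(=C)[C@H]1O[Si](C)(C)C(C)(C)C | intermediate
11 | water | O | starting material
12 | (1R,4R,5S)-4,5-bis(TBSO)-1-(hydroxymethyl)cyclopent-2-en-1-ol | CC(C)(C)[Si](C)(C)O[C@@H]1C=C[C@@](O)(CO)[C@H]1O[Si](C)(C)C(C)(C)C | intermediate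
13 | benzoyl chloride | O=C(Cl)c1ccccc1 | starting material
14 | (1R,4R,5S)-1-benzoyloxy-1-(benzoyloxymethyl)-4,5-bis(TBSO)cyclopent-2-ene | CC(C)(C)[Si](C)(C)O[C@@H]1C=C[C@@](OC(=O)c2ccccc2)(COC(=O)c2ccccc2)[C@H]1O[Si](C)(C)C(C)(C)C | intermediate
15 | bromoform | BrC(Br)Br | starting material
16 | (1R,2R,3S,4R,5S)-2-benzoyloxy-2-(benzoyloxymethyl)-6,6-dibromo-3,4-bis(TBSO)bicyclo[3.1.0]hexane | CC(C)(C)[Si](C)(C)O[C@@H]1[C@H]2C(Br)(Br)[C@H]2[C@@](OC(=O)c2ccccc2)(COC(=O)c2ccccc2)[C@H]1O[Si](C)(C)C(C)(C)C | intermediate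
17 | 2-bromocyclohexenyl (C4–C5–C6 allyl) cation triflate, O1 and O7 benzoates intact | CC(C)(C)[Si](C)(C)O[C@@H]1C=C(Br)[CH+][C@@](OC(=O)c2ccccc2)(COC(=O)c2ccccc2)[C@H]1O[Si](C)(C)C(C)(C)C.[O-]S(=O)(=O)C(F)(F)F | intermediate
18 | cis-fused 2-phenyl-1,3-dioxolan-2-ylium triflate spanning O1 and O6 | CC(C)(C)[Si](C)(C)O[C@@H]1C=C(Br)[C@@H]2OC(c3ccccc3)=[O+][C@]2(COC(=O)c2ccccc2)[C@H]1O[Si](C)(C)C(C)(C)C.[O-]S(=O)(=O)C(F)(F)F | intermediate
19 | cis-fused 2-hydroxy-2-phenyl-1,3-dioxolane (orthoacid) spanning O1 and O6 | CC(C)(C)[Si](C)(C)O[C@@H]1C=C(Br)[C@@H]2OC(O)(c3ccccc3)O[C@]2(COC(=O)c2ccccc2)[C@H]1O[Si](C)(C)C(C)(C)C | intermediate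
20 | (1S,2S,3R,6R)-6-benzoyloxy-1-(benzoyloxymethyl)-5-bromo-2,3-bis(TBSO)cyclohex-4-en-1-ol | CC(C)(C)[Si](C)(C)O[C@@H]1C=C(Br)[C@H](OC(=O)c2ccccc2)[C@@](O)(COC(=O)c2ccccc2)[C@H]1O[Si](C)(C)C(C)(C)C | intermediate
21 | (1S,2S,3R,6S)-6-benzoyloxy-1-(benzoyloxymethyl)-2,3-bis(TBSO)cyclohex-4-en-1-ol | CC(C)(C)[Si](C)(C)O[C@@H]1C=C[C@H](OC(=O)c2ccccc2)[C@@](O)(COC(=O)c2ccccc2)[C@H]1O[Si](C)(C)C(C)(C)C | intermediate
22 | (1R,2S,3R,6S)-6-benzoyloxy-1-(benzoyloxymethyl)cyclohex-4-ene-1,2,3-triol | O[C@@H]1C=C[C@H](OC(=O)c2ccccc2)[C@@](O)(COC(=O)c2ccccc2)[C@H]1O | intermediate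
23 | (1S,2S,3R,6S)-2,3-diacetoxy-6-benzoyloxy-1-(benzoyloxymethyl)cyclohex-4-en-1-ol | CC(=O)O[C@@H]1C=C[C@H](OC(=O)c2ccccc2)[C@@](O)(COC(=O)c2ccccc2)[C@H]1OC(C)=O | target

**Step count and risks**

Total step count: 15. Longest linear sequence: 15 steps, from D-arabinose.

Steps most likely to fail:

1. Step 12.
   - Risk: ionisation may be too slow, because the incipient allyl cation carries bromine on its central carbon and a C–O dipole next to each terminus. Desilylation, proton loss, a hydride shift from C3, or closure by the O7 benzoate through a six-membered ring could then overtake the five-ring capture.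
   - Fallback: lower the oxidation level of the cyclopropane before it is opened. Setting out from 16, one bromine is removed with Bu3SnH (1 equiv, Et3B/air, toluene, 0 °C), with hydrogen delivered to the open exo side of the cyclopropyl radical. This gives the endo-6-monobromide F1. AgOTf with the hindered pyridine base should open this more readily ionised halide at lower temperature. The opening passes through the bromine-free cyclohexenyl cation F2 to the dioxolanylium triflate F3. Aqueous bicarbonate then converts F3 through the orthoacid F4 into 21, where the route is rejoined and step 13 is no longer needed.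

2. Step 11.
   - Risk: the alkene is cis-disubstituted, flanked by two oxygenated carbons and shielded on both faces. Carbene addition may therefore be slower than carbene hydrolysis, and prolonged contact with hydroxide may begin to saponify the benzoates.
   - Fallback: change the order so that the carbene meets a more electron-rich, base-proof substrate. Setting out from 12, 2,2-dimethoxypropane and PPTS give the spiro-acetonide F5. CHBr3 and KOtBu in pentane (Doering–Hoffmann conditions) give the dibromocyclopropane acetonide F6. Treatment with 80% aqueous acetic acid at rt releases the dibromocyclopropane diol F7 with the secondary TBS ethers retained. Dibenzoylation as in step 10 rejoins the route at 16.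

3. Step 9.
   - Risk: site selectivity between the two alkenes of the conjugated diene may be poor, oxidation of both may occur, and facial selectivity may erode because the C3 silyl ether lies on the face that osmium must use.
   - Fallback: differentiate the two alkenes electronically. Setting out from 9, Wittig reaction with methoxymethylidenetriphenylphosphorane gives the dienol methyl ether F8 (E/Z mixture). OsO4/NMO should attack this electron-rich enol ether far faster than the ring alkene, again anti to O2, to give the hemiacetal F9. F9 collapses to the α-hydroxy aldehyde F10, and NaBH4 in MeOH at 0 °C rejoins the route at 12.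

**Further compounds**

F1 | step 12 | endo-6-monobromide of 16 (Br over the five-membered ring, H exo) | CC(C)(C)[Si](C)(C)O[C@@H]1[C@H]2[C@@H](Br)[C@H]2[C@@](OC(=O)c2ccccc2)(COC(=O)c2ccccc2)[C@H]1O[Si](C)(C)C(C)(C)C
F2 | step 12 | bromine-free cyclohexenyl cation triflate | CC(C)(C)[Si](C)(C)O[C@@H]1C=C[CH+][C@@](OC(=O)c2ccccc2)(COC(=O)c2ccccc2)[C@H]1O[Si](C)(C)C(C)(C)C.[O-]S(=O)(=O)C(F)(F)F
F3 | step 12 | bromine-free cis-fused 2-phenyl-1,3-dioxolan-2-ylium triflate | CC(C)(C)[Si](C)(C)O[C@@H]1C=C[C@@H]2OC(c3ccccc3)=[O+][C@]2(COC(=O)c2ccccc2)[C@H]1O[Si](C)(C)C(C)(C)C.[O-]S(=O)(=O)C(F)(F)F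
F4 | step 12 | bromine-free cis-fused orthoacid | CC(C)(C)[Si](C)(C)O[C@@H]1C=C[C@@H]2OC(O)(c3ccccc3)O[C@]2(COC(=O)c2ccccc2)[C@H]1O[Si](C)(C)C(C)(C)C
F5 | step 11 | O1,O7-isopropylidene derivative of 12 (spiro-1,3-dioxolane at C1) | CC(C)(C)[Si](C)(C)O[C@@H]1C=C[C@@]3(COC(C)(C)O3)[C@H]1O[Si](C)(C)C(C)(C)C
F6 | step 11 | 6,6-dibromobicyclo[3.1.0]hexane spiro-acetonide | CC(C)(C)[Si](C)(C)O[C@@H]1[C@H]2C(Br)(Br)[C@H]2[C@@]3(COC(C)(C)O3)[C@H]1O[Si](C)(C)C(C)(C)C
F7 | step 11 | 6,6-dibromobicyclo[3.1.0]hexane C1,C7-diol | CC(C)(C)[Si](C)(C)O[C@@H]1[C@H]2C(Br)(Br)[C@H]2[C@@](O)(CO)[C@H]1O[Si](C)(C)C(C)(C)C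
F8 | step 9 | 5-(methoxymethylidene)-3,4-bis(TBSO)cyclopent-1-ene (E/Z mixture) | CC(C)(C)[Si](C)(C)O[C@@H]1C=CC(=COC)[C@H]1O[Si](C)(C)C(C)(C)C
F9 | step 9 | C7 methyl hemiacetal of the α-hydroxy aldehyde (C7 epimers) | CC(C)(C)[Si](C)(C)O[C@@H]1C=C[C@@](O)(C(O)OC)[C@H]1O[Si](C)(C)C(C)(C)C
F10 | step 9 | 1-hydroxy-4,5-bis(TBSO)cyclopent-2-ene-1-carbaldehyde (O1 down) | CC(C)(C)[Si](C)(C)O[C@@H]1C=C[C@@](O)(C=O)[C@H]1O[Si](C)(C)C(C)(C)C
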